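## Retrosynthetic overview

1. Target (22) ⇐ removal of five MOM ethers ⇐ Claisen–Schmidt condensation of methyl ketone 20 with aldehyde 12 (second chalcone arm, made last).
2. Cyclohexene 20 (last ring formed) ⇐ Lewis-acid ring expansion (zwitterionic formal 1,3-shift) of vinylcyclobutane 19; this makes the C3–C4 bond and sets core C-3 and C-4.
3. Cyclobutane 19 (first ring formed) ⇐ catalytic enantioselective stepwise (2+2) annulation of chalcone 13 with the isopropenyl end of diene 18; this sets core C-5.
4. 13 ⇐ aldol condensation of aryl methyl ketone 7 (from resorcinol: MOM, ortho-lithiation/prenylation, C–H borylation, acyl Suzuki) with aldehyde 12 (from 4-bromophenol: MOM, Li/DMF).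
5. 18 ⇐ resorcinol by C-acetylation, iodination between the two oxygens, MOM protection and Heck coupling with isoprene.

Assumption: the SMILES is taken as the definition of the target, so the aroyl ring is 3,5-dihydroxy-4-prenylphenyl and the cyclohexene is (3S,4R,5S) in the core numbering C1(Me)=C2–C3(resorcinol aryl)–C4(aroyl)–C5(4-hydroxyphenyl)–C6H2 (3,4-cis, 4,5-trans).

Assumption: the (S)-prolinol-derived catalyst of step 12 is taken to open the Si face of the β-carbon of 13; if a test run shows the other sense, the mirror-image catalyst is used.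

## Route

Step 1
Reactants: 1 resorcinol
Product: 2 1,3-bis(methoxymethoxy)benzene
Conditions: MOMCl (2.4 equiv), i-Pr2NEt (3 equiv), CH2Cl2, 0 °C to rt
Reagents that add atoms: chloromethyl methyl ether (MOMCl), COCCl
Why: Amine-mediated O-alkylation (acetal protection) of both phenols gives the bis-MOM ether, whose two acetal oxygens later direct lithiation to the carbon between them.

Step 2
Reactants: 2 1,3-bis(methoxymethoxy)benzene; 3 1-bromo-3-methylbut-2-ene (prenyl bromide)
Product: 5 1,3-bis(methoxymethoxy)-2-(3-methylbut-2-en-1-yl)benzene, via 2-lithio-1,3-bis(methoxymethoxy)benzene 4 (not isolated)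
Conditions: n-BuLi (1.1 equiv), THF, 0 °C; then CuBr·SMe2 (10 mol %), 3, −78 °C to rt
Reagents that add atoms: none
Why: Directed ortho-metalation between the two MOM ethers followed by copper-assisted SN2 alkylation with the allylic bromide places the prenyl group regiospecifically at C-2.

Step 3
Reactants: 5 1,3-bis(methoxymethoxy)-2-(3-methylbut-2-en-1-yl)benzene
Product: 6 2-[3,5-bis(methoxymethoxy)-4-(3-methylbut-2-en-1-yl)phenyl]-4,4,5,5-tetramethyl-1,3,2-dioxaborolane
Conditions: B2pin2 (1.0 equiv), [Ir(OMe)(cod)]2 (1.5 mol %), 4,4'-di-tert-butyl-2,2'-bipyridine (3 mol %), THF, 80 °C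
Reagents that add atoms: bis(pinacolato)diboron, CC1(C)OB(OC1(C)C)B1OC(C)(C)C(C)(C)O1
Why: Sterically governed iridium-catalysed aromatic C–H borylation takes the only ring C–H that has no ortho substituent (para to prenyl, meta to both oxygens), while the trisubstituted prenyl alkene and the MOM ethers are inert.

Step 4
Reactants: 6 2-[3,5-bis(methoxymethoxy)-4-(3-methylbut-2-en-1-yl)phenyl]-4,4,5,5-tetramethyl-1,3,2-dioxaborolane
Product: 7 1-[3,5-bis(methoxymethoxy)-4-(3-methylbut-2-en-1-yl)phenyl]ethan-1-one
Conditions: Ac2O (1.5 equiv), Pd(OAc)2 (3 mol %), P(4-MeOC6H4)3 (7 mol %), H2O (2.5 equiv), THF, 60 °C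
Reagents that add atoms: acetic anhydride, CC(=O)OC(C)=O
Why: Acyl Suzuki–Miyaura coupling (zerovalent palladium inserts into the anhydride C–O bond and the acetate on palladium mediates transmetalation of the aryl boronate) gives the methyl ketone meta to both oxygens, a position closed to Friedel–Crafts acylation.

Step 5
Reactants: 8 4-bromophenol
Product: 9 1-bromo-4-(methoxymethoxy)benzene
Conditions: MOMCl (1.2 equiv), i-Pr2NEt (1.5 equiv), CH2Cl2, 0 °C to rt
Reagents that add atoms: chloromethyl methyl ether (MOMCl), COCCl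
Why: O-alkylation masks the phenol so that the aryl bromide can be converted into an aryllithium.

Step 6
Reactants: 9 1-bromo-4-(methoxymethoxy)benzene
Product: 12 4-(methoxymethoxy)benzaldehyde, via [4-(methoxymethoxy)phenyl]lithium 10 (not isolated), via lithium (dimethylamino)[4-(methoxymethoxy)phenyl]methanolate 11 (not isolated)
Conditions: n-BuLi (1.05 equiv), THF, −78 °C; DMF (1.5 equiv), −78 to 0 °C; H2O
Reagents that add atoms: N,N-dimethylformamide, CN(C)C=O
Why: Bromine–lithium exchange and Bouveault-type formylation, in which the tetrahedral lithium hemiaminolate survives until aqueous work-up so that no over-addition occurs.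

Step 7
Reactants: 7 1-[3,5-bis(methoxymethoxy)-4-(3-methylbut-2-en-1-yl)phenyl]ethan-1-one; 12 4-(methoxymethoxy)benzaldehyde
Product: 13 (E)-1-[3,5-bis(methoxymethoxy)-4-(3-methylbut-2-en-1-yl)phenyl]-3-[4-(methoxymethoxy)phenyl]prop-2-en-1-one
Conditions: KOH (50% aq, 3 equiv), EtOH, rt
Reagents that add atoms: none
Why: Claisen–Schmidt aldol condensation, whose E1cB dehydration gives the thermodynamic (E)-enone.

Step 8
Reactants: 1 resorcinol
Product: 14 1-(2,4-dihydroxyphenyl)ethan-1-one
Conditions: AcOH, ZnCl2 (1.2 equiv), 140 °C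
Reagents that add atoms: acetic acid, CC(=O)O
Why: Nencki (Friedel–Crafts) C-acetylation at the position para to one hydroxyl and ortho to the other.

Step 9
Reactants: 14 1-(2,4-dihydroxyphenyl)ethan-1-one
Product: 15 1-(2,4-dihydroxy-3-iodophenyl)ethan-1-one
Conditions: I2 (0.4 equiv), HIO3 (0.2 equiv), EtOH–H2O, rt
Reagents that add atoms: iodine, II; iodic acid, O[I](=O)=O
Why: Electrophilic aromatic iodination in which HIO3 reoxidises iodide so that all iodine is used and the hydrogen-bonded ketone/2-OH chelate directs substitution to C-3 between the two oxygens, the regiochemistry expected for this ketone with this reagent pair.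

Step 10
Reactants: 15 1-(2,4-dihydroxy-3-iodophenyl)ethan-1-one
Product: 16 1-[3-iodo-2,4-bis(methoxymethoxy)phenyl]ethan-1-one
Conditions: MOMCl (3 equiv), i-Pr2NEt (4 equiv), CH2Cl2, 0 °C to reflux
Reagents that add atoms: chloromethyl methyl ether (MOMCl), COCCl
Why: O-alkylation of both phenols (the chelated 2-OH needs excess reagent and heat) removes the acidic protons and prevents chromene formation in the later cationic steps.

Step 11
Reactants: 16 1-[3-iodo-2,4-bis(methoxymethoxy)phenyl]ethan-1-one; 17 isoprene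
Product: 18 1-{2,4-bis(methoxymethoxy)-3-[(1E)-3-methylbuta-1,3-dien-1-yl]phenyl}ethan-1-one
Conditions: Pd(OAc)2 (5 mol %), Bu4NCl (1 equiv), NaHCO3 (2.5 equiv), 17 (5 equiv), DMF, 80 °C, sealed tube
Reagents that add atoms: none
Why: Mizoroki–Heck reaction under ligand-free phase-transfer (Jeffery) conditions, in which the arylpalladium adds to the CH2 of the unsubstituted vinyl group of isoprene and β-hydride elimination gives the (E)-1-aryl-3-methylbuta-1,3-diene.

Step 12
Reactants: 13 (E)-1-[3,5-bis(methoxymethoxy)-4-(3-methylbut-2-en-1-yl)phenyl]-3-[4-(methoxymethoxy)phenyl]prop-2-en-1-one; 18 1-{2,4-bis(methoxymethoxy)-3-[(1E)-3-methylbuta-1,3-dien-1-yl]phenyl}ethan-1-one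
Product: 19 1-{3-[(E)-2-{(2R,3S)-2-[3,5-bis(methoxymethoxy)-4-(3-methylbut-2-en-1-yl)benzoyl]-3-[4-(methoxymethoxy)phenyl]-1-methylcyclobutyl}ethenyl]-2,4-bis(methoxymethoxy)phenyl}ethan-1-one (both epimers at cyclobutane C-1)
Conditions: oxazaborolidinium triflimide (20 mol %, made from (S)-3,3-diphenyl-1-(o-tolyl)tetrahydro-1H,3H-pyrrolo[1,2-c][1,3,2]oxazaborole and Tf2NH), 18 (1.3 equiv, slow addition), CH2Cl2, −78 °C; Et3N quench at −78 °C
Reagents that add atoms: none
Why: Proposed new method: a chiral oxazaborolidinium-catalysed, stepwise polar (2+2) annulation of a non-chelating β-aryl enone with the 1,1-disubstituted end of a 1,3-diene — the boron Lewis acid binds the carbonyl of 13 in the s-trans enone geometry and screens one β-face, the s-trans diene attacks the open Si face of the β-carbon through its unhindered CH2 terminus (Mukaiyama–Michael-type), the resulting tertiary allyl cation is born transoid so its hindered, twisted aryl-bearing end cannot reach the enolate carbon, and the B–O-bound enolate therefore collapses through carbon onto the cationic methyl-bearing carbon to give the cyclobutane, which does not re-ionise at −78 °C; this sets core C-5 (S) and the trans aroyl group, while the quaternary carbon forms as an epimer mixture that the next step erases; closest known reaction type: chiral oxazaborolidinium-catalysed enantioselective [2+2] cycloadditions of acrylates or allenoates with alkenes and enol ethers, and acid-catalysed (2+2) annulations of silyl enol ethers and 2-siloxydienes with unsaturated carbonyl compounds that stop at vinylcyclobutanes.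

Step 13
Reactants: 19 1-{3-[(E)-2-{(2R,3S)-2-[3,5-bis(methoxymethoxy)-4-(3-methylbut-2-en-1-yl)benzoyl]-3-[4-(methoxymethoxy)phenyl]-1-methylcyclobutyl}ethenyl]-2,4-bis(methoxymethoxy)phenyl}ethan-1-one
Product: 20 1-{3-[(1S,5S,6R)-6-[3,5-bis(methoxymethoxy)-4-(3-methylbut-2-en-1-yl)benzoyl]-5-[4-(methoxymethoxy)phenyl]-3-methylcyclohex-2-en-1-yl]-2,4-bis(methoxymethoxy)phenyl}ethan-1-one
Conditions: Sc(OTf)3 (20 mol %), CH2Cl2, −30 to 0 °C
Reagents that add atoms: none
Why: Lewis-acid-triggered ring expansion of a donor–acceptor vinylcyclobutane (formal 1,3-alkyl shift through a zwitterion, the same reactivity as the known rearrangement of siloxy-vinylcyclobutanes to cyclohexenes): Sc(OTf)3 on the aroyl oxygen ionises the strained bond between the aroyl-bearing carbon and the quaternary carbon (both epimers give the same scandium enolate/allyl cation pair), the cisoid cation rotamer closes at its aryl-bearing terminus to the six-membered ring, core C-5 is untouched, and the compact (endo-type) ion-pair closure with the C-5 aryl pseudo-equatorial is expected to set core C-4 trans to it and core C-3 cis to the aroyl group (minor all-trans isomer removed by chromatography).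

Step 14
Reactants: 20 1-{3-[(1S,5S,6R)-6-[3,5-bis(methoxymethoxy)-4-(3-methylbut-2-en-1-yl)benzoyl]-5-[4-(methoxymethoxy)phenyl]-3-methylcyclohex-2-en-1-yl]-2,4-bis(methoxymethoxy)phenyl}ethan-1-one; 12 4-(methoxymethoxy)benzaldehyde
Product: 21 (E)-1-{3-[(1S,5S,6R)-6-[3,5-bis(methoxymethoxy)-4-(3-methylbut-2-en-1-yl)benzoyl]-5-[4-(methoxymethoxy)phenyl]-3-methylcyclohex-2-en-1-yl]-2,4-bis(methoxymethoxy)phenyl}-3-[4-(methoxymethoxy)phenyl]prop-2-en-1-one
Conditions: KOH (aq, 3 equiv), EtOH–THF, 0 °C to rt
Reagents that add atoms: none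
Why: Claisen–Schmidt condensation at the only methyl ketone gives the (E)-enone, while the ring C–H next to the aroyl group is tertiary and flanked by two aryl-bearing carbons, so it enolises far more slowly and the three stereocentres are kept.

Step 15
Reactants: 21 (E)-1-{3-[(1S,5S,6R)-6-[3,5-bis(methoxymethoxy)-4-(3-methylbut-2-en-1-yl)benzoyl]-5-[4-(methoxymethoxy)phenyl]-3-methylcyclohex-2-en-1-yl]-2,4-bis(methoxymethoxy)phenyl}-3-[4-(methoxymethoxy)phenyl]prop-2-en-1-one
Product: 22 target
Conditions: 3 M HCl (aq), MeOH–THF, 40 °C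
Reagents that add atoms: none
Why: Acid-catalysed acetal exchange with methanol removes all five MOM groups under conditions that prenylated hydroxychalcones tolerate, and no stereocentre is touched.

## Compound list

1 | resorcinol (benzene-1,3-diol) | Oc1cccc(O)c1 | starting material
2 | 1,3-bis(methoxymethoxy)benzene | COCOc1cccc(OCOC)c1 | intermediate
3 | 1-bromo-3-methylbut-2-ene (prenyl bromide) | CC(C)=CCBr | starting material
4 | 2-lithio-1,3-bis(methoxymethoxy)benzene | [Li]c1c(OCOC)cccc1OCOC | intermediate (not isolated)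
5 | 1,3-bis(methoxymethoxy)-2-(3-methylbut-2-en-1-yl)benzene | CC(C)=CCc1c(OCOC)cccc1OCOC | intermediate
6 | 2-[3,5-bis(methoxymethoxy)-4-(3-methylbut-2-en-1-yl)phenyl]-4,4,5,5-tetramethyl-1,3,2-dioxaborolane | CC(C)=CCc1c(OCOC)cc(B2OC(C)(C)C(C)(C)O2)cc1OCOC | intermediate
7 | 1-[3,5-bis(methoxymethoxy)-4-(3-methylbut-2-en-1-yl)phenyl]ethan-1-one | CC(C)=CCc1c(OCOC)cc(C(C)=O)cc1OCOC | intermediate
8 | 4-bromophenol | Oc1ccc(Br)cc1 | starting material
9 | 1-bromo-4-(methoxymethoxy)benzene | COCOc1ccc(Br)cc1 | intermediate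
10 | [4-(methoxymethoxy)phenyl]lithium | [Li]c1ccc(OCOC)cc1 | intermediate (not isolated)
11 | lithium (dimethylamino)[4-(methoxymethoxy)phenyl]methanolate (racemic hemiaminolate) | [Li]OC(N(C)C)c1ccc(OCOC)cc1 | intermediate (not isolated)
12 | 4-(methoxymethoxy)benzaldehyde | COCOc1ccc(C=O)cc1 | intermediate
13 | (E)-1-[3,5-bis(methoxymethoxy)-4-(3-methylbut-2-en-1-yl)phenyl]-3-[4-(methoxymethoxy)phenyl]prop-2-en-1-one | CC(C)=CCc1c(OCOC)cc(C(=O)/C=C/c2ccc(OCOC)cc2)cc1OCOC | intermediate
14 | 1-(2,4-dihydroxyphenyl)ethan-1-one | CC(=O)c1ccc(O)cc1O | intermediate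
15 | 1-(2,4-dihydroxy-3-iodophenyl)ethan-1-one | CC(=O)c1ccc(O)c(I)c1O | intermediate
16 | 1-[3-iodo-2,4-bis(methoxymethoxy)phenyl]ethan-1-one | CC(=O)c1ccc(OCOC)c(I)c1OCOC | intermediate
17 | isoprene (2-methylbuta-1,3-diene) | CC(=C)C=C | starting material
18 | 1-{2,4-bis(methoxymethoxy)-3-[(1E)-3-methylbuta-1,3-dien-1-yl]phenyl}ethan-1-one | CC(=O)c1ccc(OCOC)c(/C=C/C(C)=C)c1OCOC | intermediate
19 | 1-{3-[(E)-2-{(2R,3S)-2-[3,5-bis(methoxymethoxy)-4-(3-methylbut-2-en-1-yl)benzoyl]-3-[4-(methoxymethoxy)phenyl]-1-methylcyclobutyl}ethenyl]-2,4-bis(methoxymethoxy)phenyl}ethan-1-one; aroyl and aryl trans; epimer mixture at the quaternary cyclobutane C-1, used as such | CC(C)=CCc1c(OCOC)cc(C(=O)[C@@H]2[C@@H](c3ccc(OCOC)cc3)CC2(C)/C=C/c2c(OCOC)ccc(C(C)=O)c2OCOC)cc1OCOC | intermediate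
20 | 1-{3-[(1S,5S,6R)-6-[3,5-bis(methoxymethoxy)-4-(3-methylbut-2-en-1-yl)benzoyl]-5-[4-(methoxymethoxy)phenyl]-3-methylcyclohex-2-en-1-yl]-2,4-bis(methoxymethoxy)phenyl}ethan-1-one | CC(C)=CCc1c(OCOC)cc(C(=O)[C@H]2[C@@H](c3c(OCOC)ccc(C(C)=O)c3OCOC)C=C(C)C[C@@H]2c2ccc(OCOC)cc2)cc1OCOC | intermediate
21 | (E)-1-{3-[(1S,5S,6R)-6-[3,5-bis(methoxymethoxy)-4-(3-methylbut-2-en-1-yl)benzoyl]-5-[4-(methoxymethoxy)phenyl]-3-methylcyclohex-2-en-1-yl]-2,4-bis(methoxymethoxy)phenyl}-3-[4-(methoxymethoxy)phenyl]prop-2-en-1-one | CC(C)=CCc1c(OCOC)cc(C(=O)[C@H]2[C@@H](c3c(OCOC)ccc(C(=O)/C=C/c4ccc(OCOC)cc4)c3OCOC)C=C(C)C[C@@H]2c2ccc(OCOC)cc2)cc1OCOC | intermediate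
22 | (E)-1-{3-[(1S,5S,6R)-6-[3,5-dihydroxy-4-(3-methylbut-2-en-1-yl)benzoyl]-5-(4-hydroxyphenyl)-3-methylcyclohex-2-en-1-yl]-2,4-dihydroxyphenyl}-3-(4-hydroxyphenyl)prop-2-en-1-one | CC(C)=CCc1c(O)cc(C(=O)[C@H]2[C@@H](c3c(O)ccc(C(=O)/C=C/c4ccc(O)cc4)c3O)C=C(C)C[C@@H]2c2ccc(O)cc2)cc1O | target

## Step count and risks

Total step count: 15. Longest linear sequence: 9 steps (steps 1, 2, 3, 4, 7, 12, 13, 14, 15).

The three steps most likely to fail are steps 11, 12 and 13.

Step 11 couples a doubly ortho-substituted, electron-rich aryl iodide with a volatile diene, so conversion may be slow and some arylation at the isopropenyl end can occur. The fallback sets out from 16 and installs the diene in two stages. A Heck coupling of 16 with 2-methylbut-3-en-2-ol (Pd(OAc)2, Bu4NCl, NaHCO3, DMF, 80 °C) has only one possible regiochemistry and gives the tertiary allylic alcohol 1-{3-[(E)-3-hydroxy-3-methylbut-1-en-1-yl]-2,4-bis(methoxymethoxy)phenyl}ethan-1-one F1. Acid-catalysed dehydration of this alcohol (camphorsulfonic acid, 10 mol %, toluene, 60 °C) then gives the diene, and the route is rejoined at 18.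

Step 12 is the proposed new step. It may fail in three ways: the diene may oligomerise under the cationic boron catalyst, the ion pair may close on oxygen or directly to the six-membered ring, or the enantioselectivity may be low. The fallback uses known chemistry only and sets out from 13 and 18. Heating the two in toluene at 160 °C in a sealed tube with 2,6-di-tert-butyl-4-methylphenol as inhibitor is the established thermal cycloaddition of chalcones with such aryl dienes. It gives the racemate of 20 after chromatographic removal of the minor diastereomer. Preparative HPLC on a chiral stationary phase separates 20 from its mirror image ent-20 F2. The route is rejoined at 20, and step 13 is then not needed.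

Step 13 may give too much of the all-trans isomer, or the cation may lose a proton to an open-chain triene instead of closing. The fallback sets out from 19 and comes back at 20. It replaces Lewis-acid heterolysis by a single-electron (radical-cation) vinylcyclobutane rearrangement: 9-mesityl-10-methylacridinium tetrafluoroborate (5 mol %), blue light, CH2Cl2, rt. The electron-rich aryl alkene is oxidised, the same strained bond opens to a distonic radical cation, and this recloses to the cyclohexene before back electron transfer. The fallback makes no compound outside the list, none F0.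

## Further compounds

F1 | step 11 | 1-{3-[(E)-3-hydroxy-3-methylbut-1-en-1-yl]-2,4-bis(methoxymethoxy)phenyl}ethan-1-one | CC(=O)c1ccc(OCOC)c(/C=C/C(C)(C)O)c1OCOC
F2 | step 12 | ent-20, 1-{3-[(1R,5R,6S)-6-[3,5-bis(methoxymethoxy)-4-(3-methylbut-2-en-1-yl)benzoyl]-5-[4-(methoxymethoxy)phenyl]-3-methylcyclohex-2-en-1-yl]-2,4-bis(methoxymethoxy)phenyl}ethan-1-one | CC(C)=CCc1c(OCOC)cc(C(=O)[C@@H]2[C@H](c3c(OCOC)ccc(C(C)=O)c3OCOC)C=C(C)C[C@H]2c2ccc(OCOC)cc2)cc1OCOC
F0 | step 13 | none | none
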